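**Retrosynthetic overview**
- The target is benzyl icosanoate. No ring is formed in the route: the only ring, the phenyl group, is bought in benzyl acetate.
- Key disconnection C2–C3: crossed aldol addition of the lithium enolate of benzyl acetate (C1–C2, already carrying the benzyl ester) to octadecanal (C3–C20).
- The aldol hydroxyl is a traceless handle: dehydration to the 2-enoate, then C=C hydrogenation that spares the benzyl ester.
- Octadecanal comes from 1-octadecanol by oxidation.

Assumption: the target has no stereocentre and no stereogenic double bond, so it is achiral and "single enantiomer" is met by the constitution alone.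

**Route**

Step 1
Reactants: 1 1-octadecanol
Product: 2 octadecanal
Conditions: TEMPO (10 mol%), PhI(OAc)2 (1.1 equiv), CH2Cl2, rt; use the aldehyde promptly
Reagents that add atoms: none
Why: TEMPO/PhI(OAc)2 oxidation (oxoammonium-mediated alcohol oxidation) takes a primary alcohol to the aldehyde and, with no water present to form a hydrate, does not run on to the acid; no stereocentre is involved.

Step 2
Reactants: 2 octadecanal; 3 benzyl acetate
Product: 6 racemic benzyl 3-hydroxyicosanoate, via benzyl acetate lithium enolate 4 (not isolated), via lithium aldolate 5 (not isolated)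
Conditions: 3 (1.3 equiv), LiN(iPr)2 (1.35 equiv, commercial solution), THF, −78 °C, 40 min; then 2 in THF added slowly, −78 °C, 1 h; sat. aq NH4Cl at −78 °C
Reagents that add atoms: none
Why: Directed crossed aldol addition: the ester is fully converted to its lithium enolate before the aldehyde arrives, so addition to the unhindered aldehyde at −78 °C outruns proton transfer and self-condensation; the new C3 carbinol centre forms as a racemate, which does not matter because it is removed in step 3.

Step 3
Reactants: 6 racemic benzyl 3-hydroxyicosanoate
Product: 8 benzyl (E)-icos-2-enoate, via benzyl 3-(mesyloxy)icosanoate 7 (not isolated)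
Conditions: MsCl (1.5 equiv), Et3N (3 equiv), CH2Cl2, 0 °C; then DBU (2 equiv), 0 °C to rt
Reagents that add atoms: none
Why: Mesylation makes the β-hydroxyl a leaving group and DBU then brings about E1cB elimination through the ester enolate to the conjugated, thermodynamically preferred (E)-enoate, erasing the C3 stereocentre (any Z or β,γ isomer converges in step 4).

Step 4
Reactants: 8 benzyl (E)-icos-2-enoate
Product: 9 benzyl icosanoate (eicosanoic acid phenylmethyl ester)
Conditions: H2 (1 atm), 10% Pd/C (5 mol% Pd), Ph2S (0.01 equiv), EtOAc, rt
Reagents that add atoms: none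
Why: Heterogeneous catalytic hydrogenation over Pd/C partly poisoned by Ph2S saturates the C=C bond but is too deactivated for benzylic C–O hydrogenolysis, so the benzyl ester survives; no stereocentre is formed.

**Compound list**
1 | 1-octadecanol | CCCCCCCCCCCCCCCCCCO | starting material
2 | octadecanal | CCCCCCCCCCCCCCCCCC=O | intermediate
3 | benzyl acetate | CC(=O)OCc1ccccc1 | starting material
4 | lithium enolate of benzyl acetate (lithium 1-(benzyloxy)ethenolate) | C=C(O[Li])OCc1ccccc1 | intermediate (not isolated)
5 | lithium aldolate (lithium 1-(benzyloxy)-1-oxoicosan-3-olate, racemic) | CCCCCCCCCCCCCCCCCC(O[Li])CC(=O)OCc1ccccc1 | intermediate (not isolated)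
6 | benzyl 3-hydroxyicosanoate (racemic) | CCCCCCCCCCCCCCCCCC(O)CC(=O)OCc1ccccc1 | intermediate
7 | benzyl 3-(methanesulfonyloxy)icosanoate (racemic) | CCCCCCCCCCCCCCCCCC(OS(C)(=O)=O)CC(=O)OCc1ccccc1 | intermediate (not isolated)
8 | benzyl (E)-icos-2-enoate | CCCCCCCCCCCCCCCCC/C=C/C(=O)OCc1ccccc1 | intermediate
9 | benzyl icosanoate | CCCCCCCCCCCCCCCCCCCC(=O)OCc1ccccc1 | target

**Step count and risks**
Total steps: 4. Longest linear sequence: 4 steps (1 → 2 → 6 → 8 → 9); benzyl acetate 3 is bought and enters at step 2.

Steps most likely to fail:

Step 2 (aldol). Octadecanal is waxy, sparingly soluble in THF at −78 °C and prone to trimerise on storage, so conversion may be poor or self-aldol products may appear. The fallback replaces the aldol by a crossed Claisen condensation followed by reduction. It sets out from benzyl acetate 3: its lithium enolate 4 (2.1 equiv, LiN(iPr)2, THF, −78 °C) is C-acylated with commercial octadecanoyl chloride (CCCCCCCCCCCCCCCCCC(=O)Cl) to give, after acidic work-up, benzyl 3-oxoicosanoate F1. The ketone of F1 is then reduced selectively with NaBH4 in THF/MeOH at −20 to 0 °C, and the fallback comes back to the route at 6.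

Step 3 (dehydration). Base-induced retro-aldol cleavage of 6 or a sluggish, messy elimination could lower the yield. The fallback removes the hydroxyl directly by Barton–McCombie deoxygenation. It sets out from 6, which is acylated with phenyl chlorothionoformate (pyridine, cat. DMAP, CH2Cl2, 0 °C to rt) to benzyl 3-[(phenoxycarbonothioyl)oxy]icosanoate F2. Radical reduction of F2 with Bu3SnH and AIBN in toluene at 90 °C (KF work-up, recrystallisation to remove tin residues) leaves the benzyl ester untouched, and the fallback comes back at 9, so step 4 is bypassed as well.

Step 4 (chemoselective hydrogenation). If the poisoning is not balanced, either the alkene reacts slowly or the benzyl ester is partly hydrogenolysed. The fallback gives up selectivity: it sets out from 8, which is hydrogenated exhaustively (H2, unpoisoned 10% Pd/C, EtOAc/EtOH, rt) to icosanoic acid F3. The carboxylate of F3 is then O-alkylated with benzyl bromide (K2CO3, DMF, rt), and the fallback comes back at 9.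

**Further compounds**
F1 | step 2 | benzyl 3-oxoicosanoate | CCCCCCCCCCCCCCCCCC(=O)CC(=O)OCc1ccccc1
F2 | step 3 | benzyl 3-[(phenoxycarbonothioyl)oxy]icosanoate (racemic) | CCCCCCCCCCCCCCCCCC(OC(=S)Oc1ccccc1)CC(=O)OCc1ccccc1
F3 | step 4 | icosanoic acid | CCCCCCCCCCCCCCCCCCCC(=O)O
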